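**Plan**

Ring atoms: C1 bears CO2Me and is joined to C2 by the double bond, C3 bears OAc, C4 the propanoate, C5 the 2-methylbutanoate, C6 is CH2.
Retrosynthesis: the O4, O5 and O3 acyl groups come off in that order (O5 with inversion), C3 goes back to a ketone and C1=C2 to its aldol, and the carbocycle is then cut at C1–C2 and C4–C5.
Enabling feature: C1 and C3 are 1,5-related around the six-membered ring, so at the ketone level the ring is a cyclised 2,6-dioxoheptanoate. Its O=C1–C6=C5(OR) part is a 1-oxadiene that takes up the C4 end of an enol ether, and its C2 methyl ketone can close onto the C1 keto ester.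
Forward: a vinyl ether and methyl chlorooxoacetate give the C5–C6–C1 heterodiene; silyloxyacetone gives the C2–C3–C4 enol ether. One flask joins them through a temporary dihydropyran that opens and recloses as the carbocycle (the pyranose-to-carbocycle switch of dehydroquinate synthase), then dehydration and ketone reduction follow the shikimate pathway.
Stereochemistry: the Cu(OTf)2/(S,S)-t-Bu-box catalyst sets C5 and, through the endo transition state, C4 (4,5-cis). C3 is relayed by hydride addition anti to both ethers. C5 is then inverted when the bought (R)-2-methylbutanoic acid is introduced by Mitsunobu reaction, giving 3,4-cis-4,5-trans.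
The three oxygens are told apart by origin: O3 from the ketone, O5 as the 4-methoxybenzyl (PMB) ether of the heterodiene, O4 as the TBS ether of the enol ether.

Key step: step 4

Assumption: (R)-2-methylbutanoic acid is bought enantiopure, and the (S,S) ligand is assigned to the needed facial sense at C5 from the square-planar chelate model; the (R,R) ligand would be used if the sense proved opposite.

Step 1
Reactants: 1 4-methoxybenzyl alcohol; 2 butyl vinyl ether
Product: 3 1-methoxy-4-[(vinyloxy)methyl]benzene
Conditions: Pd(OCOCF3)2 (0.5 mol%), 4,7-diphenyl-1,10-phenanthroline (0.5 mol%), Et3N (5 mol%), neat 2 (20 equiv), 75 °C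
Reagents that add atoms: none
Why: Pd(OCOCF3)2-catalysed transfer vinylation (transetherification) of a primary alcohol by an alkyl vinyl ether, driven by the excess of 2, should give the vinyl ether without forming a stereocentre.

Step 2
Reactants: 3 1-methoxy-4-[(vinyloxy)methyl]benzene; 4 methyl chlorooxoacetate
Product: 5 methyl (3E)-4-[(4-methoxybenzyl)oxy]-2-oxobut-3-enoate
Conditions: pyridine (1.3 equiv), CH2Cl2, -10 °C to rt
Reagents that add atoms: none
Why: Electrophilic C-acylation of the enol ether β-carbon by the oxalyl chloride and loss of HCl to pyridine should give the push-pull β-alkoxyvinyl keto ester as the favoured E isomer, the base protecting the acid-labile benzyl ether.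

Step 3
Reactants: 6 1-[(tert-butyldimethylsilyl)oxy]propan-2-one
Product: 7 tert-butyldimethyl({(1Z)-2-[(trimethylsilyl)oxy]prop-1-en-1-yl}oxy)silane
Conditions: TMSOTf (1.1 equiv), Et3N (1.3 equiv), CH2Cl2, 0 °C to rt
Reagents that add atoms: trimethylsilyl trifluoromethanesulfonate, C[Si](C)(C)OS(=O)(=O)C(F)(F)F
Why: Soft enolisation (silyl enol ether formation) toward the more acidic oxygen-bearing methylene under equilibrating amine/silyl triflate conditions should give the more substituted 1,2-dioxygenated enol ether as the Z isomer with both silyloxy groups cis.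

Step 4
Reactants: 5 methyl (3E)-4-[(4-methoxybenzyl)oxy]-2-oxobut-3-enoate; 7 tert-butyldimethyl({(1Z)-2-[(trimethylsilyl)oxy]prop-1-en-1-yl}oxy)silane
Product: 10 methyl (4S,5S)-4-[(tert-butyldimethylsilyl)oxy]-1-hydroxy-5-[(4-methoxybenzyl)oxy]-3-oxocyclohexane-1-carboxylate, via dihydropyran cycloadduct 8 (not isolated), via 2,6-diketo ester 9 (not isolated)
Conditions: Cu(OTf)2 (10 mol%), (S,S)-t-Bu-box = 2,2'-(propane-2,2-diyl)bis[(4S)-4-tert-butyl-4,5-dihydro-1,3-oxazole] (11 mol%), THF, -78 to -30 °C; then H2O (5 equiv), TsOH·H2O (10 mol%), 0 °C to rt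
Reagents that add atoms: none
Why: Proposed new method: the Cu(OTf)2–bis(oxazoline) complex (divalent copper) chelates the α-keto ester of 5 and activates its 1-oxadiene O=C1–C6=C5, to which the silyloxy-bearing C4 end of 7 adds (concerted endo hetero-Diels–Alder reaction or its stepwise Mukaiyama–Michael equivalent) to form C4–C5 and the temporary dihydropyran 8. Aqueous acid then hydrolyses the silyl ketal, the pyran opens to diketo ester 9, and the enol of its methyl ketone adds to the copper-bound C1 keto group to form C1–C2 in 10. The closest known reaction types are the Cu(OTf)2–bis(oxazoline)-catalysed inverse-demand hetero-Diels–Alder reaction of γ-alkoxy β,γ-unsaturated α-keto esters with enol ethers, the Ferrier pyranose-to-carbocycle rearrangement and the aldol of dehydroquinate synthase, which the step copies; untested are the fully oxygenated trisubstituted enol ether and the ring switch in the same flask. The dihydropyran closes by [4+2] cycloaddition and the carbocycle by 6-(enolendo)-exo-trig aldol addition. C5 is set by the catalyst (a tert-butyl group shields one face of the planar chelate), C4 by the Z geometry of 7 in the endo transition state (4,5-cis), and the temporary C1 carbinol by the chair transition state of the aldol (it is erased in step 5). The step needs C4 and not C3 of 7 to bond to C5 (secured by the methyl and silyloxy groups, which stabilise positive charge at C3), enolisation of 9 toward C2 only (secured because acid-catalysed enolisation is retarded at the silyloxy-bearing C4, which also keeps C4 from epimerising) and retention of the C5 ether (secured by acidic conditions, under which β-elimination is slow).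

Step 5
Reactants: 10 methyl (4S,5S)-4-[(tert-butyldimethylsilyl)oxy]-1-hydroxy-5-[(4-methoxybenzyl)oxy]-3-oxocyclohexane-1-carboxylate
Product: 11 methyl (4S,5S)-4-[(tert-butyldimethylsilyl)oxy]-5-[(4-methoxybenzyl)oxy]-3-oxocyclohex-1-ene-1-carboxylate
Conditions: Martin sulfurane Ph2S[OC(CF3)2Ph]2 (1.5 equiv), CH2Cl2, 0 °C to rt
Reagents that add atoms: none
Why: Dehydration of the tertiary aldol alcohol by the sulfurane (alkoxysulfonium formation, then loss of the acidic C2 hydrogen next to the ketone) should give only the C1=C2 enone, as dehydroquinase does, under neutral conditions that neither epimerise C4 nor expel the C5 ether.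

Step 6
Reactants: 11 methyl (4S,5S)-4-[(tert-butyldimethylsilyl)oxy]-5-[(4-methoxybenzyl)oxy]-3-oxocyclohex-1-ene-1-carboxylate
Product: 12 methyl (3R,4R,5S)-4-[(tert-butyldimethylsilyl)oxy]-3-hydroxy-5-[(4-methoxybenzyl)oxy]cyclohex-1-ene-1-carboxylate
Conditions: NaBH4, CeCl3·7H2O, MeOH, -78 °C
Reagents that add atoms: none
Why: Luche 1,2-reduction, in which hydride should add to C3 from the face opposite to the cis-disposed C4 silyl ether and C5 benzyl ether (axial attack anti to the pseudoaxial α-silyloxy group), sets C3 with O3 cis to O4.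

Step 7
Reactants: 12 methyl (3R,4R,5S)-4-[(tert-butyldimethylsilyl)oxy]-3-hydroxy-5-[(4-methoxybenzyl)oxy]cyclohex-1-ene-1-carboxylate
Product: 13 methyl (3R,4S,5S)-3-acetoxy-4-[(tert-butyldimethylsilyl)oxy]-5-[(4-methoxybenzyl)oxy]cyclohex-1-ene-1-carboxylate
Conditions: Ac2O, pyridine, DMAP (5 mol%), CH2Cl2, 0 °C
Reagents that add atoms: acetic anhydride, CC(=O)OC(C)=O
Why: DMAP-catalysed acetylation of the only free hydroxyl group installs the C3 acetate without touching a stereocentre.

Step 8
Reactants: 13 methyl (3R,4S,5S)-3-acetoxy-4-[(tert-butyldimethylsilyl)oxy]-5-[(4-methoxybenzyl)oxy]cyclohex-1-ene-1-carboxylate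
Product: 14 methyl (3R,4S,5S)-3-acetoxy-4-[(tert-butyldimethylsilyl)oxy]-5-hydroxycyclohex-1-ene-1-carboxylate
Conditions: DDQ (1.3 equiv), CH2Cl2/pH 7 phosphate buffer (10:1), 0 °C to rt
Reagents that add atoms: none
Why: Oxidative cleavage of the 4-methoxybenzyl ether by DDQ (hydride abstraction, then hydrolysis of the oxocarbenium ion) should free O5 selectively, since the silyl ether, the allylic acetate and the enoate are inert to DDQ.

Step 9
Reactants: 14 methyl (3R,4S,5S)-3-acetoxy-4-[(tert-butyldimethylsilyl)oxy]-5-hydroxycyclohex-1-ene-1-carboxylate; 15 (R)-2-methylbutanoic acid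
Product: 16 methyl (3R,4S,5R)-3-acetoxy-4-[(tert-butyldimethylsilyl)oxy]-5-{[(2R)-2-methylbutanoyl]oxy}cyclohex-1-ene-1-carboxylate
Conditions: PPh3 (1.5 equiv), DIAD (1.5 equiv), toluene, 0 °C to rt
Reagents that add atoms: none
Why: Mitsunobu esterification, in which the carboxylate of 15 displaces the C5 oxyphosphonium group by SN2 from the face opposite to the C3 and C4 substituents, should invert C5 to the 4,5-trans arrangement of the target and leave the α-stereocentre of the acid untouched because the acid is never activated as an acyl donor.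

Step 10
Reactants: 16 methyl (3R,4S,5R)-3-acetoxy-4-[(tert-butyldimethylsilyl)oxy]-5-{[(2R)-2-methylbutanoyl]oxy}cyclohex-1-ene-1-carboxylate
Product: 17 methyl (3R,4S,5R)-3-acetoxy-4-hydroxy-5-{[(2R)-2-methylbutanoyl]oxy}cyclohex-1-ene-1-carboxylate
Conditions: HF·pyridine, THF/pyridine, 0 °C to rt
Reagents that add atoms: none
Why: Fluoride cleavage of the silyl ether in a weakly acidic medium, in which migration of the neighbouring acyl groups to O4 is slow, should free the C4 hydroxyl group.

Step 11
Reactants: 17 methyl (3R,4S,5R)-3-acetoxy-4-hydroxy-5-{[(2R)-2-methylbutanoyl]oxy}cyclohex-1-ene-1-carboxylate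
Product: 18 methyl (3R,4S,5R)-3-acetoxy-5-{[(2R)-2-methylbutanoyl]oxy}-4-(propanoyloxy)cyclohex-1-ene-1-carboxylate
Conditions: (EtCO)2O (1.5 equiv), DMAP (10 mol%), pyridine, CH2Cl2, 0 °C
Reagents that add atoms: propanoic anhydride, CCC(=O)OC(=O)CC
Why: DMAP-catalysed acylation of the remaining hydroxyl group, faster than base-induced acyl migration, should complete the triester.

**Compound list**

1 | 4-methoxybenzyl alcohol | COc1ccc(CO)cc1 | starting material
2 | butyl vinyl ether | C=COCCCC | starting material
3 | 1-methoxy-4-[(vinyloxy)methyl]benzene | COc1ccc(COC=C)cc1 | intermediate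
4 | methyl chlorooxoacetate | COC(=O)C(=O)Cl | starting material
5 | methyl (3E)-4-[(4-methoxybenzyl)oxy]-2-oxobut-3-enoate | COC(=O)C(=O)/C=C/OCc1ccc(OC)cc1 | intermediate
6 | 1-[(tert-butyldimethylsilyl)oxy]propan-2-one | CC(=O)CO[Si](C)(C)C(C)(C)C | starting material
7 | tert-butyldimethyl({(1Z)-2-[(trimethylsilyl)oxy]prop-1-en-1-yl}oxy)silane | C/C(O[Si](C)(C)C)=C/O[Si](C)(C)C(C)(C)C | intermediate
8 | methyl (3S,4S)-3-[(tert-butyldimethylsilyl)oxy]-4-[(4-methoxybenzyl)oxy]-2-methyl-2-[(trimethylsilyl)oxy]-3,4-dihydro-2H-pyran-6-carboxylate (formed in the flask in step 4; ketal carbon C2 not specified) | COC(=O)C1=C[C@H](OCc2ccc(OC)cc2)[C@H](O[Si](C)(C)C(C)(C)C)C(C)(O[Si](C)(C)C)O1 | intermediate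
9 | methyl (4S,5S)-5-[(tert-butyldimethylsilyl)oxy]-4-[(4-methoxybenzyl)oxy]-2,6-dioxoheptanoate (formed in the flask in step 4) | COC(=O)C(=O)C[C@H](OCc1ccc(OC)cc1)[C@H](O[Si](C)(C)C(C)(C)C)C(C)=O | intermediate
10 | methyl (4S,5S)-4-[(tert-butyldimethylsilyl)oxy]-1-hydroxy-5-[(4-methoxybenzyl)oxy]-3-oxocyclohexane-1-carboxylate (C1 not specified) | COC(=O)C1(O)CC(=O)[C@@H](O[Si](C)(C)C(C)(C)C)[C@@H](OCc2ccc(OC)cc2)C1 | intermediate
11 | methyl (4S,5S)-4-[(tert-butyldimethylsilyl)oxy]-5-[(4-methoxybenzyl)oxy]-3-oxocyclohex-1-ene-1-carboxylate | CC(C)(C)[Si](C)(C)O[C@@H]1C(=O)C=C(C(=O)OC)C[C@@H]1OCc1ccc(OC)cc1 | intermediate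
12 | methyl (3R,4R,5S)-4-[(tert-butyldimethylsilyl)oxy]-3-hydroxy-5-[(4-methoxybenzyl)oxy]cyclohex-1-ene-1-carboxylate | CC(C)(C)[Si](C)(C)O[C@@H]1[C@H](O)C=C(C(=O)OC)C[C@@H]1OCc1ccc(OC)cc1 | intermediate
13 | methyl (3R,4S,5S)-3-acetoxy-4-[(tert-butyldimethylsilyl)oxy]-5-[(4-methoxybenzyl)oxy]cyclohex-1-ene-1-carboxylate | CC(C)(C)[Si](C)(C)O[C@@H]1[C@H](OC(C)=O)C=C(C(=O)OC)C[C@@H]1OCc1ccc(OC)cc1 | intermediate
14 | methyl (3R,4S,5S)-3-acetoxy-4-[(tert-butyldimethylsilyl)oxy]-5-hydroxycyclohex-1-ene-1-carboxylate | CC(C)(C)[Si](C)(C)O[C@@H]1[C@H](OC(C)=O)C=C(C(=O)OC)C[C@@H]1O | intermediate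
15 | (R)-2-methylbutanoic acid | CC[C@@H](C)C(=O)O | starting material
16 | methyl (3R,4S,5R)-3-acetoxy-4-[(tert-butyldimethylsilyl)oxy]-5-{[(2R)-2-methylbutanoyl]oxy}cyclohex-1-ene-1-carboxylate | CC(C)(C)[Si](C)(C)O[C@@H]1[C@H](OC(C)=O)C=C(C(=O)OC)C[C@H]1OC(=O)[C@H](C)CC | intermediate
17 | methyl (3R,4S,5R)-3-acetoxy-4-hydroxy-5-{[(2R)-2-methylbutanoyl]oxy}cyclohex-1-ene-1-carboxylate | O[C@@H]1[C@H](OC(C)=O)C=C(C(=O)OC)C[C@H]1OC(=O)[C@H](C)CC | intermediate
18 | methyl (3R,4S,5R)-3-acetoxy-5-{[(2R)-2-methylbutanoyl]oxy}-4-(propanoyloxy)cyclohex-1-ene-1-carboxylate | CCC(=O)O[C@@H]1[C@H](OC(C)=O)C=C(C(=O)OC)C[C@H]1OC(=O)[C@H](C)CC | target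

Total step count: 11. Longest linear sequence: 10 steps (steps 1, 2, 4, 5, 6, 7, 8, 9, 10, 11; step 3 is a side branch).

**Steps most likely to fail**

Step 4. The enol ether may add with the wrong regiochemistry or with poor facial selectivity, the C5 ether may be lost by β-elimination once the pyran has opened, and enolisation of the diketo ester may be slow or may epimerise C4. The fallback uses known chemistry only and separates the two bond-forming events. From 5 and 7 only the Cu(OTf)2–bis(oxazoline) hetero-Diels–Alder reaction is run, a documented reaction type for γ-alkoxy unsaturated keto esters, and dihydropyran 8 is isolated. PPTS in wet acetone opens it to 9, and the carbocycle is closed in a separate flask by enamine catalysis (pyrrolidinium acetate, the Robinson-type cycloaldolisation known for 2,6-dioxo esters), which comes back to the route at 10. No compound outside the compound list is made (F0).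

Step 9. Anti elimination of the oxyphosphonium group toward C6 may outrun substitution, and the weakly acidic, α-branched acid may attack too slowly. The fallback decouples inversion from acylation. From 14 a Mitsunobu reaction with chloroacetic acid, a stronger acid that favours substitution, should give methyl (3R,4S,5R)-3-acetoxy-4-[(tert-butyldimethylsilyl)oxy]-5-[(chloroacetyl)oxy]cyclohex-1-ene-1-carboxylate F1. Thiourea and NaHCO3 in EtOH remove the chloroacetate selectively beside the acetate and give methyl (3R,4S,5R)-3-acetoxy-4-[(tert-butyldimethylsilyl)oxy]-5-hydroxycyclohex-1-ene-1-carboxylate F2. Steglich esterification of F2 with 15 (DCC, DMAP cat., CH2Cl2, 0 °C) proceeds with retention and comes back to the route at 16.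

Step 5. Dehydration at the ketone level may be followed by loss of the C5 ether and aromatisation, or by epimerisation at C4 next to the ketone. The fallback changes the order, as in the classical quinate-to-shikimate conversions. From 10 the ketone is reduced first (NaBH4, MeOH, -40 °C, hydride anti to the cis C4 and C5 ethers) to methyl (3R,4R,5S)-4-[(tert-butyldimethylsilyl)oxy]-1,3-dihydroxy-5-[(4-methoxybenzyl)oxy]cyclohexane-1-carboxylate F3. The secondary hydroxyl group is acetylated (Ac2O, pyridine) to methyl (3R,4S,5S)-3-acetoxy-4-[(tert-butyldimethylsilyl)oxy]-1-hydroxy-5-[(4-methoxybenzyl)oxy]cyclohexane-1-carboxylate F4. The tertiary alcohol is dehydrated last with SOCl2/pyridine, which comes back to the route at 13.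

**Further compounds**

F0 | step 4 | none | none
F1 | step 9 | methyl (3R,4S,5R)-3-acetoxy-4-[(tert-butyldimethylsilyl)oxy]-5-[(chloroacetyl)oxy]cyclohex-1-ene-1-carboxylate | CC(C)(C)[Si](C)(C)O[C@@H]1[C@H](OC(C)=O)C=C(C(=O)OC)C[C@H]1OC(=O)CCl
F2 | step 9 | methyl (3R,4S,5R)-3-acetoxy-4-[(tert-butyldimethylsilyl)oxy]-5-hydroxycyclohex-1-ene-1-carboxylate | CC(C)(C)[Si](C)(C)O[C@@H]1[C@H](OC(C)=O)C=C(C(=O)OC)C[C@H]1O
F3 | step 5 | methyl (3R,4R,5S)-4-[(tert-butyldimethylsilyl)oxy]-1,3-dihydroxy-5-[(4-methoxybenzyl)oxy]cyclohexane-1-carboxylate (C1 not specified) | COC(=O)C1(O)C[C@@H](O)[C@@H](O[Si](C)(C)C(C)(C)C)[C@@H](OCc2ccc(OC)cc2)C1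
F4 | step 5 | methyl (3R,4S,5S)-3-acetoxy-4-[(tert-butyldimethylsilyl)oxy]-1-hydroxy-5-[(4-methoxybenzyl)oxy]cyclohexane-1-carboxylate (C1 not specified) | COC(=O)C1(O)C[C@@H](OC(C)=O)[C@@H](O[Si](C)(C)C(C)(C)C)[C@@H](OCc2ccc(OC)cc2)C1
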